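**Retrosynthetic overview**

1. Both flavan units are bought with every ring and the C2/C3 stereocentres in place: (+)-dihydromyricetin 1 (upper unit, 2R,3R) and (−)-epicatechin 2 (lower unit, 2R,3R). No protecting groups are used.
2. The only disconnection is the C4–C8 interflavan bond, cut the way the plant makes it: an extension-unit electrophile plus a starter-unit nucleophile.
3. The electrophile comes from C4=O of 1 by reduction to the flavan-3,4-diol (leucodelphinidin 3) and ionisation to the C4 cation / ring A quinone methide 4. The nucleophile is C8–H of 2.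
4. Capture of 4 by 2 gives gallocatechin-(4α→8)-epicatechin 5. C4 (S) is the only stereocentre made, set anti to the 3-OH.
5. Ring order: no ring is built. Rings A, B and C of both units come intact from 1 and 2, and the whole sequence runs in one flask.

Assumption: the SMILES is read as gallocatechin-(4α→8)-epicatechin (upper unit 2R,3S,4S, 2,3-trans-3,4-trans; lower unit 2R,3R), and commercial (+)-dihydromyricetin is taken as the (2R,3R) enantiomer, its ee being checked by chiral HPLC before use.

**Route**

Step 1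
Reactants: 1 (+)-dihydromyricetin (2R,3R; 1 equiv); 2 (−)-epicatechin (2R,3R; 4 equiv, the excess is recovered)
Product: 5 gallocatechin-(4α→8)-epicatechin, via leucodelphinidin 3 (not isolated), via C4 cation 4 (not isolated)
Conditions: NaBH4 (6 equiv, in EtOH, added over 30 min), degassed EtOH, Ar, 20 °C, 1 h; then degassed H2O, AcOH to pH 5, 20 °C, 1 h; EtOAc extraction, Sephadex LH-20 (EtOH), C18 preparative HPLC
Reagents that add atoms: none
Why: NaBH4 reduction of the aryl ketone gives the flavan-3,4-diol 3, whose benzylic 4-OH ionises at pH 5 to cation 4 (stabilised by the 5,7-dioxygenated ring A as a quinone methide), and a biomimetic Friedel–Crafts (SN1) capture by the phloroglucinol-type ring A of 2 then forms the interflavan bond at C8 (the more nucleophilic site, flanked by O1 and the 7-OH) from the face anti to the 3-OH of the half-chair cation with its 2-aryl group equatorial, which sets C4 as S (3,4-trans, 4α) without touching C2 or C3 of either unit.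

**Compound list**

1 | (+)-dihydromyricetin (ampelopsin), (2R,3R)-3,5,7-trihydroxy-2-(3,4,5-trihydroxyphenyl)chroman-4-one | Oc1cc(O)c2c(c1)O[C@H](c1cc(O)c(O)c(O)c1)[C@@H](O)C2=O | starting material
2 | (−)-epicatechin, (2R,3R)-2-(3,4-dihydroxyphenyl)chromane-3,5,7-triol (2,3-cis) | Oc1cc(O)c2c(c1)O[C@H](c1ccc(O)c(O)c1)[C@H](O)C2 | starting material
3 | 2,3-trans-3,4-trans-leucodelphinidin, (2R,3S,4R)-2-(3,4,5-trihydroxyphenyl)chromane-3,4,5,7-tetrol | Oc1cc(O)c2c(c1)O[C@H](c1cc(O)c(O)c(O)c1)[C@@H](O)[C@@H]2O | intermediate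
4 | gallocatechin C4 cation, (2R,3S)-3,5,7-trihydroxy-2-(3,4,5-trihydroxyphenyl)chroman-4-ylium (protonated ring A quinone methide) | Oc1cc(O)c2c(c1)O[C@H](c1cc(O)c(O)c(O)c1)[C@@H](O)[CH+]2 | intermediate
5 | gallocatechin-(4α→8)-epicatechin, (2R,3S,4S)-4-[(2R,3R)-2-(3,4-dihydroxyphenyl)-3,5,7-trihydroxychroman-8-yl]-2-(3,4,5-trihydroxyphenyl)chromane-3,5,7-triol | Oc1cc(O)c2c(c1)O[C@H](c1cc(O)c(O)c(O)c1)[C@@H](O)[C@@H]2c1c(O)cc(O)c2c1O[C@H](c1ccc(O)c(O)c1)[C@H](O)C2 | target

**Step count and risks**

Total step count: 1. Longest linear sequence: 1.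

Expected outcome, by analogy with the same condensation in closely related dimers: about 20–30 % of 5 from 1, with the 4→8 product favoured over 4→6 by roughly 8–10 : 1 and 3,4-trans over 3,4-cis by at least 10 : 1. Most of the excess 2 is recovered from the first LH-20 fractions.

The route has a single step, so the three entries are the three stages of step 1, most risky first.

1. Step 1, capture of cation 4 by 2. Risks: 3 condenses with itself through its own ring A, 4 attacks product 5 to give trimers, and 5 re-ionises in the acid.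

2. Step 1, borohydride reduction of 1. Risks: in the basic medium the pyrogallol ring autoxidises, ring C opens and C2 epimerises, or the chelated, phenolate-deactivated ketone reduces incompletely. The fallback is a biocatalytic reduction at neutral pH and sets out from 1. Recombinant dihydroflavonol 4-reductase with catalytic NADPH (recycled by glucose dehydrogenase and D-glucose) in KH2PO4/K2HPO4 buffer, pH 6.5, 30 °C, under Ar gives the natural 2,3-trans-3,4-cis-leucodelphinidin F1. After 2 (4 equiv) is added and the pH is brought to 5, F1 ionises to the same cation 4, where the fallback comes back to the route.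

3. Step 1, regiochemistry and isolation. Risks: the 4→6 isomer and mixed oligomers are formed in larger amounts than expected or cannot be separated from 5. The fallback is a benzyl-protected coupling, in which C8 attack is essentially exclusive and all intermediates run on silica. It sets out from 2 and 1.
   - BnBr and K2CO3 in DMF (0 °C to 20 °C, Ar) convert 2 into 5,7,3',4'-tetra-O-benzyl-epicatechin F2 and 1 into 5,7,3',4',5'-penta-O-benzyl-dihydromyricetin F3.
   - NaBH4 in THF/EtOH reduces F3 to penta-O-benzyl-leucodelphinidin F4.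
   - TMSOTf (Me3SiOSO2CF3, 0.2 equiv) in CH2Cl2 at −78 °C ionises F4 to the penta-O-benzyl C4 cation F5, which F2 (3 equiv) captures at C8, anti to the 3-OH, to give nona-O-benzyl-gallocatechin-(4α→8)-epicatechin F6.
   - H2 (1 atm) over Pd(OH)2 on carbon in THF/MeOH/H2O at 20 °C removes the nine benzyl groups, and the fallback comes back to the route at 5.

**Further compounds**

F1 | step 1 | 2,3-trans-3,4-cis-leucodelphinidin, (2R,3S,4S)-2-(3,4,5-trihydroxyphenyl)chromane-3,4,5,7-tetrol | Oc1cc(O)c2c(c1)O[C@H](c1cc(O)c(O)c(O)c1)[C@@H](O)[C@H]2O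
F2 | step 1 | 5,7,3',4'-tetra-O-benzyl-epicatechin, (2R,3R) | c1ccccc1COc1cc(OCc3ccccc3)c2c(c1)O[C@H](c1ccc(OCc3ccccc3)c(OCc3ccccc3)c1)[C@H](O)C2
F3 | step 1 | 5,7,3',4',5'-penta-O-benzyl-dihydromyricetin, (2R,3R) | c1ccccc1COc1cc(OCc3ccccc3)c2c(c1)O[C@H](c1cc(OCc3ccccc3)c(OCc3ccccc3)c(OCc3ccccc3)c1)[C@@H](O)C2=O
F4 | step 1 | 5,7,3',4',5'-penta-O-benzyl-leucodelphinidin, (2R,3S,4R), 2,3-trans-3,4-trans | c1ccccc1COc1cc(OCc3ccccc3)c2c(c1)O[C@H](c1cc(OCc3ccccc3)c(OCc3ccccc3)c(OCc3ccccc3)c1)[C@@H](O)[C@@H]2O
F5 | step 1 | penta-O-benzyl-gallocatechin C4 cation, (2R,3S) | c1ccccc1COc1cc(OCc3ccccc3)c2c(c1)O[C@H](c1cc(OCc3ccccc3)c(OCc3ccccc3)c(OCc3ccccc3)c1)[C@@H](O)[CH+]2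
F6 | step 1 | nona-O-benzyl-gallocatechin-(4α→8)-epicatechin, upper unit (2R,3S,4S), lower unit (2R,3R) | c1ccccc1COc1cc(OCc3ccccc3)c2c(c1)O[C@H](c1cc(OCc3ccccc3)c(OCc3ccccc3)c(OCc3ccccc3)c1)[C@@H](O)[C@@H]2c1c(OCc3ccccc3)cc(OCc3ccccc3)c2c1O[C@H](c1ccc(OCc3ccccc3)c(OCc3ccccc3)c1)[C@H](O)C2
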